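Partner over starting material, as charged, is 70.0 % in alpha, beta, eta and zeta alike. We call this ratio the ceiling: the share of the starting material that can become target if each target spends one partner. That makes partner the limiting reagent. The zero of our scale is the equal charge of the midnight run, with a ceiling of 100 %. The noon run has 47.0 % and the autumn run 46.7 %. Their last readings, 64.2 %, 18.6 % and 25.7 %, stand below these, so the one-to-one is our assumption, not a reading.

| flask | starting material | partner | temperature | remark | time |
|---|---|---|---|---|---|
| noon | 10 mM | 4.7 mM | −30 °C | run made earlier |  |
| midnight | 10 mM | 10 mM | 0 °C | run made earlier |  |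
| autumn | 15 mM | 7 mM | −30 °C | run made earlier |  |
| alpha | 10 mM | 7.00 mM |  | at −25 °C until 1.5 min, from then on at 25 °C | 3.0 min |
| beta | 10 mM | 7.00 mM | −25 °C |  | 3.0 min |
| eta | 10 mM | 7.00 mM | 0 °C |  | 3.0 min |
| zeta | 10 mM | 7.00 mM | 25 °C |  | 3.0 min |

| run | time / s | target / % | starting material / % |
|---|---|---|---|
| noon | 20.0 | 3.6 | 96.2 |
| noon | 40.0 | 7.8 | 91.8 |
| noon | 60.0 | 11.5 | 88.5 |
| noon | 80.0 | 12.5 | 85.8 |
| noon | 120 | 18.6 | 81.3 |
| midnight | 10.0 | 35.6 | 64.5 |
| midnight | 12.0 | 38.2 | 60.5 |
| midnight | 20.0 | 49.6 | 50.3 |
| midnight | 25.0 | 54.1 | 45.7 |
| midnight | 40.0 | 64.2 | 36.2 |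
| autumn | 10.0 | 4.3 | 96.1 |
| autumn | 15.0 | 6.5 | 96.0 |
| autumn | 30.0 | 10.0 | 90.0 |
| autumn | 60.0 | 16.7 | 85.1 |
| autumn | 120 | 25.7 | 75.2 |

(each reading ± 1 percentage point)

- the analysis behind the earlier runs scatters by 1 percentage point, standard deviation
- a reading or a percentage of target counts all its forms, free or not

The bench rule says that of two flasks with the same charge the warmer holds more target at a fixed time. The early pace of the midnight run, at 0 °C, reads about 19.8 times that of the noon run, at −30 °C, with partner charged 2.13 times as high. Target and starting material still add up to 100 % at the last midnight reading, so no loss shows there.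

The border of the rule is a ratio too: reading over ceiling. The last midnight reading is 0.917 of the ceiling of our flasks. Eta stands at the same temperature with less partner, but it has 4.50 times that time. So we expect eta close under its ceiling, and there the rule stops: on the one-to-one, zeta, at 25 °C, can add the room left beneath 70.0 %, and no more. Alpha, warmed halfway, has the same ceiling. We commit to beta well below the ceiling and to eta and zeta near it. But the runs stop at 0 °C, so how target fares at 25 °C is not read.

1. which flask leads in amount of target, in percent of the starting material charged ("all alike" within 1.5 percentage points) (alpha / beta / eta / zeta / all alike)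
2. how much target is there at the end, in percent of the starting material charged: alpha
3. how much target is there at the end, in percent of the starting material charged: beta
4. how much target is there at the end, in percent of the starting material charged: eta
5. how much target is there at the end, in percent of the starting material charged: zeta

The forecast gave 67 % for alpha, 42 % for beta, 63 % for eta and 69 % for zeta, in its words: “Zeta leads narrowly over alpha”.

The flasks give 55.7 % in alpha, 43.1 % in beta, 62.1 % in eta and 46.3 % in zeta, so eta leads.

    starting material + partner → target, rate k1*[starting material]*[partner]^1.5 (k = 250 /M^1.5/s, Ea = 38.0 kJ/mol)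
    target → over-reaction product (k = 0.0100 /s, Ea = 81.0 kJ/mol)
    crystals ⇌ target, rate k3*(cs3 - [target]) while solid is left; crystals form when [target] > cs3 (solubility = 1.20 mM, k = 0.350 /s)
    (constants at 25 °C)

Target here counts its crystals too. Eta's target is 0.887 of the ceiling. Zeta falls below it in target, but at 3.00 min its target of 46.3 % and its over-reaction product of 22.5 % together make 68.8 %, against the same 70.0 %. The neighbouring flask is eta with 17 mM of starting material and the same partner. Its ceiling is 41.2 %. At the end that flask holds 2.69 % of its partner charge and 59.9 % of starting material, and its target stands at 39.4 % against that ceiling of 41.2 %.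

(Readings and results come from a simulation with made-up constants.)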